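Rings: A = plain cyclopentene, B = ester-bearing cyclopentene, C = cycloheptene, D = piperidine, E = tetrahydropyran hemiketal; Ca = quaternary carbon shared by B, C and D, Cb = spiro carbon of D/E, Cc = bridgehead CH of C/D.
Retrosynthesis: NCH3 and hemiketal last; ring B cut at C=C(CO2Me) (aldol condensation); ring C cut at Cc–CH2 (7-endo radical closure onto a vinyl dienone); ring A cut to a γ-keto ester (Dieckmann); rings D/E traced to a pyrrolidin-3-ol bearing a 2,2-disubstituted oxirane.
Forward: pyrrolidinone → Ca (Pd allylation) → alkenyl addition, epoxidation → pyrrolidine → piperidin-3-one (ring D) with Cb and ring E → ring A → ring C → ring B → deprotection, ester, NCH3.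
Enabling feature: in ring D, Cb carries OCH2 and sits between Cc (kept as C=O until ring C is closed, then used as the radical site) and quaternary Ca. This β-hydroxy ketone with a quaternary α-carbon is the retron of a semipinacol shift of an α-hydroxy epoxide in a ring one atom smaller.
Stereochemistry: Ca from the enantioselective decarboxylative allylation; Cb from a catalyst-controlled epoxidation, relayed with inversion in the 1,2-shift; Cc from the geometry of the bridging radical closure; the hemiketal carbon is thermodynamic.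
Key step: step 10

Remarks on the chemistry (assumptions):
- The hemiketal carbon of the target is taken to be the thermodynamically preferred anomer (axial OH, equatorial ethyl, Ca equatorial on ring E), so it is set by equilibration when the ketal is hydrolysed.
- The carbinol centres of 15, 16, 24, 25 and the ketal carbon of 18–28 are carried as mixtures because they are destroyed or equilibrated later; their SMILES leave them undefined.
- From 17 on, the OCH2 group on Cb is cis (on ring D) to the ring-A-forming arm on Ca.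

Step 1
Reactants: 1 2-methylenepropane-1,3-diol; 2 trimethyl orthoacetate
Product: 3 methyl 4-(hydroxymethyl)pent-4-enoate
Conditions: 1 (3 equiv), EtCO2H (cat.), 110 °C, MeOH distilled off
Reagents that add atoms: none
Why: Johnson–Claisen rearrangement of the mixed ketene acetal formed at one of the two equivalent allylic hydroxyls; excess diol limits a second rearrangement and no stereocentre is formed.

Step 2
Reactants: 3 methyl 4-(hydroxymethyl)pent-4-enoate; 4 1-tert-butyl 3-ethyl 4-oxopyrrolidine-1,3-dicarboxylate
Product: 5 1-tert-butyl 3-(5-methoxy-2-methylidene-5-oxopentyl) 4-oxopyrrolidine-1,3-dicarboxylate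
Conditions: DMAP (cat.), toluene, reflux, 4 Å sieves
Reagents that add atoms: none
Why: DMAP-catalysed transesterification, which is specific to β-keto esters, so the ordinary methyl ester of 3 is not exchanged.

Step 3
Reactants: 5 β-keto ester; 6 tert-butyl acrylate
Product: 7 1-tert-butyl 3-(5-methoxy-2-methylidene-5-oxopentyl) 3-(3-tert-butoxy-3-oxopropyl)-4-oxopyrrolidine-1,3-dicarboxylate (racemic)
Conditions: K2CO3 (cat.), MeCN, rt
Reagents that add atoms: none
Why: Michael addition of the doubly activated methine; the racemic quaternary centre is erased on decarboxylation in step 4, and the tert-butyl ester is chosen because it resists lactonisation and Claisen chemistry later.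

Step 4
Reactants: 7 allyl-type β-keto ester
Product: 8 tert-butyl (3S)-3-(3-tert-butoxy-3-oxopropyl)-3-(5-methoxy-2-methylidene-5-oxopentyl)-4-oxopyrrolidine-1-carboxylate
Conditions: Pd2(dba)3 (2.5 mol%), (R)-t-BuPHOX (6 mol%), toluene, 30 °C
Reagents that add atoms: none
Why: Decarboxylative asymmetric allylic alkylation (Tsuji allylation): zerovalent palladium ionises the allyl ester, CO2 is lost and the ligand-bound π-allyl/enolate pair recombines regiospecifically at the fully substituted α-carbon; the 2-substituted allyl unit has equivalent termini, and the PHOX ligand (antipode chosen by analogy with carbocyclic 2-alkyl-2-allyl ketones) selects the enolate face to give Ca as the (S) centre.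

Step 5
Reactants: 9 ethyl 3-oxopentanoate; 10 2,3-dibromoprop-1-ene
Product: 11 ethyl 2-(2-bromoprop-2-en-1-yl)-3-oxopentanoate
Conditions: K2CO3, acetone, reflux
Reagents that add atoms: none
Why: SN2 alkylation of the β-keto ester by the allylic bromide; the vinylic bromide is inert.

Step 6
Reactants: 11 alkylated β-keto ester
Product: 12 6-bromohept-6-en-3-one
Conditions: LiCl, H2O, DMSO, 150 °C
Reagents that add atoms: none
Why: Krapcho dealkoxycarbonylation of a β-keto ester.

Step 7
Reactants: 12 6-bromohept-6-en-3-one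
Product: 13 2-bromo-5,5-dimethoxyhept-1-ene
Conditions: HC(OMe)3, MeOH, TsOH (cat.), rt
Reagents that add atoms: trimethyl orthoformate COC(OC)OC
Why: Acid-catalysed ketalisation driven by the orthoester; it masks the ethyl ketone against the organolithium and later supplies ring E.

Step 8
Reactants: 8 pyrrolidinone; 13 2-bromo-5,5-dimethoxyhept-1-ene
Product: 15 tert-butyl (3S)-3-(3-tert-butoxy-3-oxopropyl)-4-(5,5-dimethoxyhept-1-en-2-yl)-4-hydroxy-3-(5-methoxy-2-methylidene-5-oxopentyl)pyrrolidine-1-carboxylate (both C4 epimers), via alkenyllithium 14 (not isolated)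
Conditions: 13, t-BuLi (2.0 equiv), Et2O, −78 °C; CeCl3, THF, −78 °C; then 8; H2O
Reagents that add atoms: none
Why: Bromine–lithium exchange gives the vinyllithium, which CeCl3 renders less basic, so it adds 1,2 to the hindered, enolisable ketone faster than to the esters or carbamate at −78 °C; both carbinol epimers are used because this carbon becomes the ketone in step 10.

Step 9
Reactants: 15 tertiary allylic alcohol
Product: 16 tert-butyl (3S)-3-(3-tert-butoxy-3-oxopropyl)-4-[(2S)-2-(3,3-dimethoxypentyl)oxiran-2-yl]-4-hydroxy-3-(5-methoxy-2-methylidene-5-oxopentyl)pyrrolidine-1-carboxylate (both C4 epimers)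
Conditions: Hf(Ot-Bu)4 (10 mol%), C2-symmetric bis-hydroxamic acid ligand from trans-cyclohexane-1,2-diamine (12 mol%, antipode as required), cumene hydroperoxide, toluene, 0 °C
Reagents that add atoms: cumene hydroperoxide CC(C)(OO)c1ccccc1
Why: Hydroxyl-directed, catalyst-controlled epoxidation of a tertiary allylic alcohol by a chiral tetravalent hafnium bis-hydroxamate; binding of the carbinol oxygen makes it selective for the allylic alkene over the remote one, and the ligand should deliver oxygen to the same alkene face in both carbinol epimers, fixing the (S) oxirane carbon.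

Step 10
Reactants: 16 epoxy alcohol
Product: 18 tert-butyl (6R,11R)-11-(3-tert-butoxy-3-oxopropyl)-3-ethyl-3-methoxy-11-(5-methoxy-2-methylidene-5-oxopentyl)-7-oxo-2-oxa-9-azaspiro[5.5]undecane-9-carboxylate (ketal anomers), via hydroxy ketone 17 (not isolated)
Conditions: BF3·OEt2 (1.2 equiv), CH2Cl2, −78 °C; Et3N; then PPTS (cat.), MeOH, rt
Reagents that add atoms: none
Why: BF3 coordinates the oxirane oxygen, the C–O bond at the fully substituted oxirane carbon (future Cb) ionises, and the quaternary ring carbon Ca shifts antiperiplanar from the carbinol carbon to Cb while the carbinol oxygen collapses to the ketone; the closest known reaction type is the Lewis-acid semipinacol rearrangement of 2,3-epoxy alcohols with ring enlargement. Ring D is therefore not closed by a cyclisation but arises from the pyrrolidine by insertion of Cb into the Ca–C(carbinol) bond (five- to six-membered), and ring E closes afterwards in 6-exo-trig fashion when the freed OCH2 hydroxyl adds to the oxocarbenium ion of the dimethyl ketal. Cb is formed with inversion at the oxirane carbon, so its configuration is the one written into the epoxide in step 9, Ca migrates with retention, and the ketal carbon is an inconsequential anomeric mixture. The step needs Ca to migrate in preference to the NCH2 carbon, which is secured because Ca is the more substituted, electron-richer terminus while NCH2 is deactivated by the carbamate nitrogen; the carbinol configuration is irrelevant because that carbon becomes sp2. Low temperature keeps the tert-butyl carbamate and ester intact, and the acidic methanol funnels any enol ether or open hydroxy ketone into the single cyclic methyl ketal.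

Step 11
Reactants: 18 spiroketal piperidinone
Product: 20 tert-butyl (6R,11R)-11-(3-tert-butoxy-3-oxopropyl)-3-ethyl-3-methoxy-11-(5-methoxy-2,5-dioxopentyl)-7-oxo-2-oxa-9-azaspiro[5.5]undecane-9-carboxylate, via ozonide 19 (not isolated)
Conditions: O3, CH2Cl2, −78 °C; then PPh3, rt
Reagents that add atoms: ozone [O-][O+]=O
Why: Ozonolysis of the only C=C bond (1,1-disubstituted) unmasks the γ-keto ester; carbamate, esters and ketal are inert.

Step 12
Reactants: 20 γ-keto ester
Product: 21 tert-butyl (6R,11R)-11-(3-tert-butoxy-3-oxopropyl)-11-(2,5-dioxocyclopentyl)-3-ethyl-3-methoxy-7-oxo-2-oxa-9-azaspiro[5.5]undecane-9-carboxylate (drawn as the diketone, present as the enol)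
Conditions: KOt-Bu (2.2 equiv), THF, 0 → 40 °C; then AcOH
Reagents that add atoms: none
Why: Dieckmann-type cyclisation of a γ-keto ester to the 2-substituted cyclopentane-1,3-dione (ring A), pulled forward by formation of the vinylogous carboxylate; the tert-butyl ester is too hindered to act as acceptor and aldol additions to the piperidinone carbonyl are reversible.

Step 13
Reactants: 21 cyclopentane-1,3-dione
Product: 22 enol triflate: the 11-[5-oxo-2-(trifluoromethanesulfonyloxy)cyclopent-1-en-1-yl] analogue of 21 (Ca and Cb as in 18)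
Conditions: PhNTf2, Et3N, DMAP (cat.), CH2Cl2, 0 °C → rt
Reagents that add atoms: N-phenylbis(trifluoromethanesulfonimide) O=S(=O)(N(c1ccccc1)S(=O)(=O)C(F)(F)F)C(F)(F)F
Why: O-sulfonylation of the acidic 1,3-dione; its two carbonyls are equivalent, so a single vinylogous acyl triflate results.

Step 14
Reactants: 22 enol triflate
Product: 23 vinyl dienone: the 11-(2-ethenyl-5-oxocyclopent-1-en-1-yl) analogue (Ca and Cb as in 18)
Conditions: tributyl(vinyl)stannane, Pd(PPh3)4 (5 mol%), LiCl (3 equiv), THF, 65 °C
Reagents that add atoms: tributyl(vinyl)stannane C=C[Sn](CCCC)(CCCC)CCCC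
Why: Stille coupling of a β-triflyloxy enone, with LiCl assisting transmetalation.

Step 15
Reactants: 23 vinyl dienone
Product: 24 the 7-hydroxy analogue of 23 (both C7 epimers)
Conditions: NaBH4, MeOH/CH2Cl2 (1:1), −78 °C
Reagents that add atoms: none
Why: Chemoselective borohydride reduction: the saturated α-amino ketone should react faster at −78 °C than the cross-conjugated, tetrasubstituted dienone; the epimers are used together because this carbon becomes a radical.

Step 16
Reactants: 24 secondary alcohol
Product: 25 the 7-O-(phenoxythiocarbonyl) derivative of 24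
Conditions: PhOC(S)Cl, pyridine, DMAP (cat.), CH2Cl2, rt
Reagents that add atoms: O-phenyl chlorothionoformate S=C(Cl)Oc1ccccc1
Why: Acylation of the secondary alcohol to the thionocarbonate, the Barton–McCombie radical precursor.

Step 17
Reactants: 25 thionocarbonate
Product: 26 ring-C-closed tetracyclic enone: N-Boc piperidine (ring D) bridged across Ca and Cc by cycloheptene ring C, which is fused to cyclopentenone ring A; Ca keeps the CH2CH2CO2t-Bu arm, Cb the spiro methyl ketal ring E
Conditions: Bu3SnH (1.3 equiv, syringe pump), AIBN (cat.), toluene, 100 °C, 3 mM; then DBU, rt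
Reagents that add atoms: none
Why: Barton–McCombie-type C–O homolysis gives the secondary ring radical, which at low stannane concentration adds 7-endo-trig to the vinyl terminus (a radical 1,6-conjugate addition giving an oxygen-stabilised dienyl radical) and closes ring C; only the cis-bridged product is geometrically possible, so Cc is set by Ca, and DBU moves any β,γ-isomer into conjugation.

Step 18
Reactants: 26 tetracyclic enone
Product: 28 N-Boc, tert-butyl ester, O-methyl ketal of the target skeleton (ring B closed, dienoate), via aldol adduct 27 (not isolated)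
Conditions: KOt-Bu (0.3 equiv), t-BuOH/THF, 50 °C
Reagents that add atoms: none
Why: Intramolecular aldol condensation: the ester enolate adds to the ring-A carbonyl (5-(enolexo)-exo-trig, the only cyclisation open to it) and E1cB dehydration gives the tetrasubstituted, fully conjugated dienoate; no stereocentre is formed.

Step 19
Reactants: 28 protected pentacycle
Product: 29 N-desmethyl amino acid hemiketal
Conditions: TFA/CH2Cl2/H2O (10:10:1), anisole, 0 °C → rt
Reagents that add atoms: water O
Why: Acidolysis removes the tert-butyl carbamate and tert-butyl ester and hydrolyses the methyl ketal; the hemiketal should equilibrate to the anomer with axial hydroxyl and equatorial ethyl, which is the target configuration.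

Step 20
Reactants: 29 amino acid
Product: 30 N-desmethyl target (secondary amine, methyl ester)
Conditions: Me3SiCHN2, MeOH/toluene, 0 °C
Reagents that add atoms: trimethylsilyldiazomethane C[Si](C)(C)C=[N+]=[N-]
Why: O-methylation of the carboxylic acid by diazomethane generated in situ; the ammonium nitrogen and the hemiketal hydroxyl are not acidic enough to react.

Step 21
Reactants: 30 secondary amine
Product: 31 target CNP0192143.3
Conditions: CH2O (aq), HCO2H, 50 °C
Reagents that add atoms: formaldehyde C=O
Why: Eschweiler–Clarke methylation through the iminium ion and hydride transfer from formate; it cannot over-alkylate and touches no stereocentre.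

Compound list
1 | 2-methylenepropane-1,3-diol | C=C(CO)CO | starting material
2 | trimethyl orthoacetate | CC(OC)(OC)OC | starting material
3 | methyl 4-(hydroxymethyl)pent-4-enoate | COC(=O)CCC(=C)CO | intermediate
4 | 1-tert-butyl 3-ethyl 4-oxopyrrolidine-1,3-dicarboxylate | CCOC(=O)C1CN(C(=O)OC(C)(C)C)CC1=O | starting material
5 | 1-tert-butyl 3-(5-methoxy-2-methylidene-5-oxopentyl) 4-oxopyrrolidine-1,3-dicarboxylate | COC(=O)CCC(=C)COC(=O)C1CN(C(=O)OC(C)(C)C)CC1=O | intermediate
6 | tert-butyl acrylate | C=CC(=O)OC(C)(C)C | starting material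
7 | 1-tert-butyl 3-(5-methoxy-2-methylidene-5-oxopentyl) 3-(3-tert-butoxy-3-oxopropyl)-4-oxopyrrolidine-1,3-dicarboxylate (racemic) | COC(=O)CCC(=C)COC(=O)C1(CCC(=O)OC(C)(C)C)CN(C(=O)OC(C)(C)C)CC1=O | intermediate
8 | tert-butyl (3S)-3-(3-tert-butoxy-3-oxopropyl)-3-(5-methoxy-2-methylidene-5-oxopentyl)-4-oxopyrrolidine-1-carboxylate | CC(C)(C)OC(=O)CC[C@]1(CC(=C)CCC(=O)OC)CN(C(=O)OC(C)(C)C)CC1=O | intermediate
9 | ethyl 3-oxopentanoate | CCC(=O)CC(=O)OCC | starting material
10 | 2,3-dibromoprop-1-ene | C=C(Br)CBr | starting material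
11 | ethyl 2-(2-bromoprop-2-en-1-yl)-3-oxopentanoate | CCC(=O)C(CC(Br)=C)C(=O)OCC | intermediate
12 | 6-bromohept-6-en-3-one | CCC(=O)CCC(Br)=C | intermediate
13 | 2-bromo-5,5-dimethoxyhept-1-ene | CCC(OC)(OC)CCC(Br)=C | intermediate
14 | (5,5-dimethoxyhept-1-en-2-yl)lithium | [Li]C(=C)CCC(OC)(OC)CC | intermediate
15 | tert-butyl (3S)-3-(3-tert-butoxy-3-oxopropyl)-4-(5,5-dimethoxyhept-1-en-2-yl)-4-hydroxy-3-(5-methoxy-2-methylidene-5-oxopentyl)pyrrolidine-1-carboxylate (C4 epimers) | CCC(OC)(OC)CCC(=C)C1(O)CN(C(=O)OC(C)(C)C)C[C@]1(CCC(=O)OC(C)(C)C)CC(=C)CCC(=O)OC | intermediate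
16 | tert-butyl (3S)-3-(3-tert-butoxy-3-oxopropyl)-4-[(2S)-2-(3,3-dimethoxypentyl)oxiran-2-yl]-4-hydroxy-3-(5-methoxy-2-methylidene-5-oxopentyl)pyrrolidine-1-carboxylate (C4 epimers) | CCC(OC)(OC)CC[C@]1(CO1)C2(O)CN(C(=O)OC(C)(C)C)C[C@]2(CCC(=O)OC(C)(C)C)CC(=C)CCC(=O)OC | intermediate
17 | tert-butyl (4R,5R)-5-(3-tert-butoxy-3-oxopropyl)-4-(3,3-dimethoxypentyl)-4-(hydroxymethyl)-5-(5-methoxy-2-methylidene-5-oxopentyl)-3-oxopiperidine-1-carboxylate | CCC(OC)(OC)CC[C@@]1(CO)C(=O)CN(C(=O)OC(C)(C)C)C[C@]1(CCC(=O)OC(C)(C)C)CC(=C)CCC(=O)OC | intermediate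
18 | tert-butyl (6R,11R)-11-(3-tert-butoxy-3-oxopropyl)-3-ethyl-3-methoxy-11-(5-methoxy-2-methylidene-5-oxopentyl)-7-oxo-2-oxa-9-azaspiro[5.5]undecane-9-carboxylate (ketal anomers) | CCC1(OC)CC[C@@]2(CO1)C(=O)CN(C(=O)OC(C)(C)C)C[C@]2(CCC(=O)OC(C)(C)C)CC(=C)CCC(=O)OC | intermediate
19 | ozonide (1,2,4-trioxolane at the methylidene carbon) of 18 | CCC1(OC)CC[C@@]2(CO1)C(=O)CN(C(=O)OC(C)(C)C)C[C@]2(CCC(=O)OC(C)(C)C)CC3(CCC(=O)OC)OCOO3 | intermediate
20 | tert-butyl (6R,11R)-11-(3-tert-butoxy-3-oxopropyl)-3-ethyl-3-methoxy-11-(5-methoxy-2,5-dioxopentyl)-7-oxo-2-oxa-9-azaspiro[5.5]undecane-9-carboxylate | CCC1(OC)CC[C@@]2(CO1)C(=O)CN(C(=O)OC(C)(C)C)C[C@]2(CCC(=O)OC(C)(C)C)CC(=O)CCC(=O)OC | intermediate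
21 | tert-butyl (6R,11R)-11-(3-tert-butoxy-3-oxopropyl)-11-(2,5-dioxocyclopentyl)-3-ethyl-3-methoxy-7-oxo-2-oxa-9-azaspiro[5.5]undecane-9-carboxylate | CCC1(OC)CC[C@@]2(CO1)C(=O)CN(C(=O)OC(C)(C)C)C[C@]2(CCC(=O)OC(C)(C)C)C1C(=O)CCC1=O | intermediate
22 | enol triflate: 11-[5-oxo-2-(trifluoromethanesulfonyloxy)cyclopent-1-en-1-yl] analogue of 21 | CCC1(OC)CC[C@@]2(CO1)C(=O)CN(C(=O)OC(C)(C)C)C[C@]2(CCC(=O)OC(C)(C)C)C1=C(OS(=O)(=O)C(F)(F)F)CCC1=O | intermediate
23 | vinyl dienone: 11-(2-ethenyl-5-oxocyclopent-1-en-1-yl) analogue | CCC1(OC)CC[C@@]2(CO1)C(=O)CN(C(=O)OC(C)(C)C)C[C@]2(CCC(=O)OC(C)(C)C)C1=C(C=C)CCC1=O | intermediate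
24 | 7-hydroxy analogue of 23 (C7 epimers) | CCC1(OC)CC[C@@]2(CO1)C(O)CN(C(=O)OC(C)(C)C)C[C@]2(CCC(=O)OC(C)(C)C)C1=C(C=C)CCC1=O | intermediate
25 | 7-O-(phenoxythiocarbonyl) derivative of 24 | CCC1(OC)CC[C@@]2(CO1)C(OC(=S)Oc1ccccc1)CN(C(=O)OC(C)(C)C)C[C@]2(CCC(=O)OC(C)(C)C)C1=C(C=C)CCC1=O | intermediate
26 | ring-C-closed tetracyclic enone (rings A, C, D, E; Ca bears CH2CH2CO2t-Bu) | CCC1(OC)CC[C@@]2(CO1)[C@@H]1CCC3=C(C(=O)CC3)[C@@]2(CCC(=O)OC(C)(C)C)CN(C(=O)OC(C)(C)C)C1 | intermediate
27 | aldol adduct (ring B closed, tertiary hydroxyl on the former ring-A carbonyl carbon) | CCC1(OC)CC[C@@]2(CO1)[C@@H]1CCC3=C4C(O)(C(C(=O)OC(C)(C)C)C[C@@]42CN(C(=O)OC(C)(C)C)C1)CC3 | intermediate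
28 | N-Boc, tert-butyl ester, O-methyl ketal of the target skeleton | CCC1(OC)CC[C@@]2(CO1)[C@@H]1CCC3=C4C(=C(C(=O)OC(C)(C)C)C[C@@]42CN(C(=O)OC(C)(C)C)C1)CC3 | intermediate
29 | N-desmethyl amino acid hemiketal | CC[C@]1(O)CC[C@@]2(CO1)[C@@H]1CCC3=C4C(=C(C(=O)O)C[C@@]42CNC1)CC3 | intermediate
30 | N-desmethyl target (secondary amine, methyl ester) | CC[C@]1(O)CC[C@@]2(CO1)[C@@H]1CCC3=C4C(=C(C(=O)OC)C[C@@]42CNC1)CC3 | intermediate
31 | CNP0192143.3 | CC[C@]1(O)CC[C@@]2(CO1)[C@@H]1CCC3=C4C(=C(C(=O)OC)C[C@@]42CN(C)C1)CC3 | target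

Total step count: 21. Longest linear sequence: 18 (steps 1–4, then 8–21).

Steps most likely to fail

1. Step 10. The developing tertiary cation may be intercepted by the carbamate carbonyl or by the ionised ketal, the NCH2 carbon may shift in place of Ca, and any lack of uniformity in the oxirane configuration from step 9 is passed on to Cb. Fallback, which uses no oxirane and no Lewis acid: it sets out from allylic alcohol 15. N-(Phenylseleno)phthalimide with a trace of camphorsulfonic acid in CH2Cl2 forms a seleniranium ion on the 1,1-disubstituted alkene, and the 1,2-shift of Ca through this bridged ion gives the ring-enlarged phenylselenomethyl ketone F1, in which Cb is set in the shift itself (diastereomers separated here). Oxidation to the selenoxide (H2O2, −20 °C) and seleno-Pummerer rearrangement (Ac2O, NaOAc; then K2CO3, MeOH) give the keto aldehyde F2. NaBH(OAc)3 reduces only the aldehyde, and the fallback comes back at hydroxy ketone 17, which is ketalised to 18 as in the second half of step 10.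

2. Step 17. Hydrogen transfer to the secondary radical can outrun the slow 7-endo closure (plain deoxygenation), or the radical may add 6-exo. Fallback, a reductive ketone–dienone coupling in place of an alkyl radical: it sets out from keto dienone 23. SmI2 with HMPA and t-BuOH in THF at −78 °C reduces the dienone, whose vinyl terminus adds to the ring ketone carbon and closes ring C as the bridgehead tertiary alcohol F3. Methyl chlorooxoacetate with DMAP gives the mixed methyl oxalate F4, and Bu3SnH with AIBN in refluxing toluene removes the oxalate through the bridgehead radical, which can only take up hydrogen in the bridged configuration; the fallback comes back at 26.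

3. Step 15. Reduction of the dienone carbonyl (1,2 or 1,4) can compete with reduction of the hindered ring ketone. Fallback, which masks ring A as its dione enolate and changes the order of events: it sets out from dione 21. As its potassium enolate (KOt-Bu, MeOH/THF, 0 °C) the vinylogous carboxylate is inert to NaBH4, so only the ring ketone is reduced and the hydroxy dione F5 results. PhNTf2 with Et3N sulfonylates only the acidic dione to the hydroxy enol triflate F6, and Stille coupling as in step 14 brings the fallback back at 24.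

Further compounds
F1 | step 10 | tert-butyl 5-(3-tert-butoxy-3-oxopropyl)-4-(3,3-dimethoxypentyl)-5-(5-methoxy-2-methylidene-5-oxopentyl)-3-oxo-4-[(phenylselanyl)methyl]piperidine-1-carboxylate (Ca, Cb as in 17) | CCC(OC)(OC)CC[C@@]1(C[Se]c2ccccc2)C(=O)CN(C(=O)OC(C)(C)C)C[C@]1(CCC(=O)OC(C)(C)C)CC(=C)CCC(=O)OC
F2 | step 10 | tert-butyl 5-(3-tert-butoxy-3-oxopropyl)-4-(3,3-dimethoxypentyl)-4-formyl-5-(5-methoxy-2-methylidene-5-oxopentyl)-3-oxopiperidine-1-carboxylate (Ca, Cb as in 17) | CCC(OC)(OC)CC[C@@]1(C=O)C(=O)CN(C(=O)OC(C)(C)C)C[C@]1(CCC(=O)OC(C)(C)C)CC(=C)CCC(=O)OC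
F3 | step 17 | bridgehead tertiary alcohol of 26 (hydroxyl in place of the bridgehead hydrogen at Cc) | CCC1(OC)CC[C@@]2(CO1)[C@]1(O)CCC3=C(C(=O)CC3)[C@@]2(CCC(=O)OC(C)(C)C)CN(C(=O)OC(C)(C)C)C1
F4 | step 17 | mixed methyl oxalate of F3 | CCC1(OC)CC[C@@]2(CO1)[C@]1(OC(=O)C(=O)OC)CCC3=C(C(=O)CC3)[C@@]2(CCC(=O)OC(C)(C)C)CN(C(=O)OC(C)(C)C)C1
F5 | step 15 | 7-hydroxy analogue of dione 21 (C7 epimers) | CCC1(OC)CC[C@@]2(CO1)C(O)CN(C(=O)OC(C)(C)C)C[C@]2(CCC(=O)OC(C)(C)C)C1C(=O)CCC1=O
F6 | step 15 | 7-hydroxy analogue of enol triflate 22 (C7 epimers) | CCC1(OC)CC[C@@]2(CO1)C(O)CN(C(=O)OC(C)(C)C)C[C@]2(CCC(=O)OC(C)(C)C)C1=C(OS(=O)(=O)C(F)(F)F)CCC1=O
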